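**Retrosynthetic overview**
- The target is epioritin-(4β→3)-epioritin-4β-ol, and both halves are the same (2R,3R,4S) flavan unit. It is therefore cut into two molecules of one 2,3-cis flavene 3,4-oxide plus one water: the interflavanyl oxygen is the oxirane oxygen of the lower half (epoxonium relay), not a free 3-OH.
- The two oxiranes are closed side by side in one flask from the all-trans 3-bromo-4-ol and opened into each other in the same operation. Inversion at C3 puts the oxirane syn to the aryl group.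
- The bromohydrin comes from the (2S)-flav-3-ene. Ring C comes from a 2'-hydroxychalcone by 1,2-reduction and catalytic asymmetric cyclodehydration, which sets C2, the only catalyst-controlled centre.
- The chalcone comes from gallacetophenone (ring A) and 4-(benzyloxy)benzaldehyde (ring B).
- Ring order: rings A and B are bought; ring C is closed for each half; the two oxiranes are formed and consumed in the key operation; the benzyl ethers come off last.

Assumption: the catalyst antipode in step 3 (and in its fallback) is whichever one is found to give the (2S)-flavene. Unprimed locants are the upper (4-O-linked) unit, primed locants the lower (3-O-linked) unit.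

**Step 1**
Reactants: 1 1-(2,3,4-trihydroxyphenyl)ethan-1-one (gallacetophenone)
Product: 2 1-[3,4-bis(benzyloxy)-2-hydroxyphenyl]ethan-1-one
Conditions: BnBr (2.1 equiv), K2CO3 (2.2 equiv), DMF, 0 °C → rt
Reagents that add atoms: benzyl bromide, BrCc1ccccc1
Why: Williamson etherification; the 2-OH is held in a strong hydrogen bond to the acetyl carbonyl and stays free while the 3- and 4-phenoxides are alkylated; no stereocentre.

**Step 2**
Reactants: 2 1-[3,4-bis(benzyloxy)-2-hydroxyphenyl]ethan-1-one; 3 4-(benzyloxy)benzaldehyde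
Product: 4 (E)-1-[3,4-bis(benzyloxy)-2-hydroxyphenyl]-3-[4-(benzyloxy)phenyl]prop-2-en-1-one
Conditions: KOH, EtOH/H2O, rt; aq. HCl to pH 6
Reagents that add atoms: none
Why: Claisen–Schmidt aldol condensation of the methyl ketone with a non-enolisable aldehyde; E1cB dehydration gives only the E-enone; no stereocentre.

**Step 3**
Reactants: 4 (E)-1-[3,4-bis(benzyloxy)-2-hydroxyphenyl]-3-[4-(benzyloxy)phenyl]prop-2-en-1-one
Product: 6 (2S)-7,8-bis(benzyloxy)-2-[4-(benzyloxy)phenyl]-2H-chromene, via allylic alcohol 5 (not isolated)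
Conditions: NaBH4, CeCl3·7H2O, THF/MeOH, −20 °C; pH 7 buffer, extract; then the appropriate enantiomer of 3,3'-bis(2,4,6-triisopropylphenyl)-BINOL N-triflyl phosphoramide (5 mol %), 4 Å MS, PhMe, −78 → −60 °C
Reagents that add atoms: none
Why: Luche 1,2-reduction gives the racemic o-hydroxybenzylic allylic alcohol; the strong chiral Brønsted acid dehydrates it to a vinyl o-quinone methide/diarylallyl cation held in a chiral contact ion pair, and enantioselective intramolecular allylic substitution (oxa-6π ring closure) by the phenol oxygen sets C2 under catalyst control, the carbinol centre of 5 being erased on ionisation.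

**Step 4**
Reactants: 6 (2S)-7,8-bis(benzyloxy)-2-[4-(benzyloxy)phenyl]-2H-chromene
Product: 7 (2R,3S,4R)-7,8-bis(benzyloxy)-2-[4-(benzyloxy)phenyl]-3-bromo-3,4-dihydro-2H-chromen-4-ol
Conditions: NBS (1.05 equiv), acetone/H2O (4:1), 0 °C, dark; recrystallise
Reagents that add atoms: N-bromosuccinimide, O=C1CCC(=O)N1Br; water, O
Why: Bromohydrin formation (cohalogenation): Br+ adds to C3 on the face opposite the 2-aryl group and water opens the bromonium/benzylic cation at C4 anti to bromine, so C3 and C4 of the 2,3-trans-3,4-trans bromohydrin are set by substrate control from C2.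

**Step 5**
Reactants: 7 (2R,3S,4R)-7,8-bis(benzyloxy)-2-[4-(benzyloxy)phenyl]-3-bromo-3,4-dihydro-2H-chromen-4-ol (two molecules)
Product: 12 hexa-O-benzyl-epioritin-(4β→3)-epioritin-4β-ol, via epoxide 8 (not isolated), via silyloxy carbenium triflate 9 (not isolated), via dimeric carbenium triflate 10 (not isolated), via dimeric silyl ether 11 (not isolated)
Conditions: KN(SiMe3)2 (1.0 equiv), PhMe, −20 → 0 °C; evaporate, CH2Cl2, filter under Ar; half of the solution into TBSOTf (0.5 equiv), 2,6-di-tert-butyl-4-methylpyridine (0.1 equiv), CH2Cl2, −78 °C; second half added slowly, −78 °C; aq. NaHCO3/THF, −78 → 0 °C; then Bu4NF, AcOH, THF, 0 °C → rt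
Reagents that add atoms: water, O
Why: Proposed new method: the alkoxide displaces the anti C3 bromide (intramolecular Williamson, inversion at C3), so both molecules close to the oxirane syn to the 2-aryl group, two oxirane rings being formed in this one operation; TBSOTf opens one oxirane to the O3-silylated C4 carbenium ion (stabilised by O1 and the 7-benzyloxy group, O3 capped by the bulky silyl group), the oxygen of the second oxirane adds to C4 anti to the axial 3-OTBS group (4β, 3,4-trans) to give an epoxonium ion in which that oxygen stays on C3' with retention, the epoxonium opens at benzylic C4' and water adds there trans to the 3'-O substituent (4'β-OH), so C3, C4, C3' and C4' all come from the two syn oxiranes and the (4→3) connectivity is fixed by mechanism; the closest known reaction types are silyl triflate or Lewis acid opening of epoxides by oxygen nucleophiles, epoxonium intermediates of cationic epoxide oligomerisation and epoxide-opening cascades, and the 4β-selective capture of 2,3-cis-flavan-4-yl cations used in proanthocyanidin synthesis.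

**Step 6**
Reactants: 12 hexa-O-benzyl-epioritin-(4β→3)-epioritin-4β-ol
Product: 13 epioritin-(4β→3)-epioritin-4β-ol (CNP0266687.1)
Conditions: H2 (1 atm), Pd(OH)2/C, THF/MeOH (1:1), rt; filter; Sephadex LH-20
Reagents that add atoms: none
Why: Hydrogenolysis of the six aryl benzyl ethers, which under neutral conditions are cleaved much faster than the secondary benzylic alcohol, the interflavanyl benzylic ether and the C2–O1 bond; no stereocentre is touched.

**Compound list**

1 | 1-(2,3,4-trihydroxyphenyl)ethan-1-one (gallacetophenone) | CC(=O)c1ccc(O)c(O)c1O | starting material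

2 | 1-[3,4-bis(benzyloxy)-2-hydroxyphenyl]ethan-1-one | CC(=O)c1ccc(OCc2ccccc2)c(OCc2ccccc2)c1O | intermediate

3 | 4-(benzyloxy)benzaldehyde | O=Cc1ccc(OCc2ccccc2)cc1 | starting material

4 | (E)-1-[3,4-bis(benzyloxy)-2-hydroxyphenyl]-3-[4-(benzyloxy)phenyl]prop-2-en-1-one | O=C(/C=C/c1ccc(OCc2ccccc2)cc1)c1ccc(OCc2ccccc2)c(OCc2ccccc2)c1O | intermediate

5 | (E)-1-[3,4-bis(benzyloxy)-2-hydroxyphenyl]-3-[4-(benzyloxy)phenyl]prop-2-en-1-ol (racemic at C1) | OC(/C=C/c1ccc(OCc2ccccc2)cc1)c1ccc(OCc2ccccc2)c(OCc2ccccc2)c1O | intermediate (not isolated)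

6 | (2S)-7,8-bis(benzyloxy)-2-[4-(benzyloxy)phenyl]-2H-chromene | c1ccccc1COc1ccc(cc1)[C@H]2Oc3c(ccc(OCc4ccccc4)c3OCc4ccccc4)C=C2 | intermediate

7 | (2R,3S,4R)-7,8-bis(benzyloxy)-2-[4-(benzyloxy)phenyl]-3-bromo-3,4-dihydro-2H-chromen-4-ol (2,3-trans-3,4-trans) | c1ccccc1COc1ccc(cc1)[C@H]2Oc3c(ccc(OCc4ccccc4)c3OCc4ccccc4)[C@@H](O)[C@@H]2Br | intermediate

8 | (2R,3R,4R)-7,8-bis(benzyloxy)-2-[4-(benzyloxy)phenyl]-3,4-epoxy-3,4-dihydro-2H-chromene (oxirane syn to the 2-aryl group) | c1ccccc1COc1ccc(cc1)[C@H]2Oc3c(ccc(OCc4ccccc4)c3OCc4ccccc4)[C@H]4O[C@@H]24 | intermediate (not isolated)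

9 | (2R,3R)-7,8-bis(benzyloxy)-2-[4-(benzyloxy)phenyl]-3-[(tert-butyldimethylsilyl)oxy]-3,4-dihydro-2H-chromen-4-ylium triflate (ion pair/covalent 4-triflate) | c1ccccc1COc1ccc(cc1)[C@H]2Oc3c(ccc(OCc4ccccc4)c3OCc4ccccc4)[CH+][C@H]2O[Si](C)(C)C(C)(C)C.[O-]S(=O)(=O)C(F)(F)F | intermediate (not isolated)

10 | dimeric carbenium triflate: 3-O-TBS-hexa-O-benzyl-epioritin-(4β→3)-epioritin-4'-ylium triflate | c1ccccc1COc1ccc([C@H]2Oc3c(ccc(OCc4ccccc4)c3OCc4ccccc4)[C@H](O[C@H]3[C@@H](c4ccc(OCc5ccccc5)cc4)Oc4c(ccc(OCc5ccccc5)c4OCc5ccccc5)[CH+]3)[C@H]2O[Si](C)(C)C(C)(C)C)cc1.[O-]S(=O)(=O)C(F)(F)F | intermediate (not isolated)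

11 | 3-O-TBS-hexa-O-benzyl-epioritin-(4β→3)-epioritin-4β-ol | c1ccccc1COc1ccc([C@H]2Oc3c(ccc(OCc4ccccc4)c3OCc4ccccc4)[C@H](O[C@H]3[C@@H](c4ccc(OCc5ccccc5)cc4)Oc4c(ccc(OCc5ccccc5)c4OCc5ccccc5)[C@@H]3O)[C@H]2O[Si](C)(C)C(C)(C)C)cc1 | intermediate (not isolated)

12 | hexa-O-benzyl-epioritin-(4β→3)-epioritin-4β-ol: (2R,3R,4S)-7,8-bis(benzyloxy)-2-[4-(benzyloxy)phenyl]-3-({(2R,3R,4S)-7,8-bis(benzyloxy)-2-[4-(benzyloxy)phenyl]-3-hydroxy-3,4-dihydro-2H-chromen-4-yl}oxy)-3,4-dihydro-2H-chromen-4-ol | c1ccccc1COc1ccc([C@H]2Oc3c(ccc(OCc4ccccc4)c3OCc4ccccc4)[C@H](O[C@H]3[C@@H](c4ccc(OCc5ccccc5)cc4)Oc4c(ccc(OCc5ccccc5)c4OCc5ccccc5)[C@@H]3O)[C@H]2O)cc1 | intermediate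

13 | (2R,3R,4S)-3-{[(2R,3R,4S)-3,7,8-trihydroxy-2-(4-hydroxyphenyl)-3,4-dihydro-2H-chromen-4-yl]oxy}-2-(4-hydroxyphenyl)-3,4-dihydro-2H-chromene-4,7,8-triol (epioritin-(4β→3)-epioritin-4β-ol, CNP0266687.1) | Oc1ccc([C@H]2Oc3c(ccc(O)c3O)[C@H](O[C@H]3[C@@H](c4ccc(O)cc4)Oc4c(ccc(O)c4O)[C@@H]3O)[C@H]2O)cc1 | target

**Totals**
Total step count: 6. Longest linear sequence: 6 steps (1 → 2 → 4 → 6 → 7 → 12 → 13).

**Three steps most likely to fail**

Step 5 is the most exposed. The relay is statistical (monomer diol and trimers compete with the dimer), the C4 cation can rearrange to the flavan-3-one or C-alkylate ring A, and the stoichiometry of the silyl triflate is critical. The fallback keeps the silyl triflate donor but replaces the oxirane acceptor by a discrete alcohol. Setting out from 7, the epoxide 8 is made as before and one half is opened with buffered acetic acid (AcOH, NaOAc, CH2Cl2, 0 °C) to the trans hydroxy acetate (2R,3S,4S)-7,8-bis(benzyloxy)-2-[4-(benzyloxy)phenyl]-3-hydroxy-3,4-dihydro-2H-chromen-4-yl acetate F1, whose only free hydroxyl is the 3-OH. The other half is turned into donor 9 with TBSOTf and coupled with F1 (2,6-di-tert-butyl-4-methylpyridine, CH2Cl2, −78 °C; aq. NaHCO3) to the doubly masked dimer 3-O-TBS-4'-O-acetyl-hexa-O-benzyl-epioritin-(4β→3)-epioritin-4β-ol F2. K2CO3 in methanol removes the acetate and the route is rejoined at 11, which is desilylated to 12 as in step 5.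

Step 3 carries the enantioselectivity risk: the cation is unusually electron-rich, and the flavene can racemise by re-ionisation under the acid. The fallback is resolution instead of asymmetric induction. Setting out from 4, the enone is reduced as in step 3 and the crude alcohol 5 is cyclised without chiral control (p-TsOH cat., CH2Cl2, rt) to racemic 7,8-bis(benzyloxy)-2-[4-(benzyloxy)phenyl]-2H-chromene F3. Kinetic resolution by epoxidation with NaOCl and [(R,R)- or (S,S)-N,N'-bis(3,5-di-tert-butylsalicylidene)-1,2-cyclohexanediaminato]manganese chloride (trivalent manganese; 4-phenylpyridine N-oxide, CH2Cl2, 0 °C, about 60 % conversion) consumes the (2R)-enantiomer as its labile oxide and leaves the (2S)-flavene 6, where the route is rejoined.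

Step 6 risks over-reduction, since the interflavanyl C4–O bond and the 4'-OH are both benzylic. The fallback is a silane-mediated benzyl-to-silyl exchange followed by fluoride, without hydrogen gas. Setting out from 12, Pd(OAc)2 (cat.), Et3SiH and Et3N in CH2Cl2 at rt convert the six aryl benzyl ethers into triethylsilyl ethers, giving the hexakis-O-(triethylsilyl) ether of epioritin-(4β→3)-epioritin-4β-ol F4. Bu4NF/AcOH (THF, 0 °C) then releases 13.

**Further compounds**

F1 | step 5 | (2R,3S,4S)-7,8-bis(benzyloxy)-2-[4-(benzyloxy)phenyl]-3-hydroxy-3,4-dihydro-2H-chromen-4-yl acetate | c1ccccc1COc1ccc(cc1)[C@H]2Oc3c(ccc(OCc4ccccc4)c3OCc4ccccc4)[C@H](OC(C)=O)[C@H]2O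

F2 | step 5 | 3-O-TBS-4'-O-acetyl-hexa-O-benzyl-epioritin-(4β→3)-epioritin-4β-ol | c1ccccc1COc1ccc([C@H]2Oc3c(ccc(OCc4ccccc4)c3OCc4ccccc4)[C@H](O[C@H]3[C@@H](c4ccc(OCc5ccccc5)cc4)Oc4c(ccc(OCc5ccccc5)c4OCc5ccccc5)[C@@H]3OC(C)=O)[C@H]2O[Si](C)(C)C(C)(C)C)cc1

F3 | step 3 | racemic 7,8-bis(benzyloxy)-2-[4-(benzyloxy)phenyl]-2H-chromene (no defined stereocentre) | c1ccccc1COc1ccc(cc1)C2Oc3c(ccc(OCc4ccccc4)c3OCc4ccccc4)C=C2

F4 | step 6 | hexakis-O-(triethylsilyl) ether of epioritin-(4β→3)-epioritin-4β-ol | CC[Si](CC)(CC)Oc1ccc([C@H]2Oc3c(ccc(O[Si](CC)(CC)CC)c3O[Si](CC)(CC)CC)[C@H](O[C@H]3[C@@H](c4ccc(O[Si](CC)(CC)CC)cc4)Oc4c(ccc(O[Si](CC)(CC)CC)c4O[Si](CC)(CC)CC)[C@@H]3O)[C@H]2O)cc1
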